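The earlier runs and the new flask are calculated on assumed constants; noise was put on by code.

The easy step was to ask how many times the substrate had halved. In the south-west run 57% was left at 6.00 min, which is 0.811 halvings, and in the north-east run 28% was left at the same time, which is 1.84. The number of times a flask has halved its substrate, its half-life count, was what I carried.

common to all: substrate 0.80 M

| flask | free catalyst | remark | time |
|---|---|---|---|
| south-west | 23 mM | run made earlier |  |
| north-east | 54 mM | run made earlier |  |
| dawn | 12 mM |  | 8.0 min |
| autumn | 24 mM |  | 8.0 min |
| winter | 48 mM |  | 8.0 min |

| run | time / min | target / % | catalyst intermediate B / % | over-reaction product / % | substrate / % |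
|---|---|---|---|---|---|
| south-west | 0.417 | 1 | 1 | 0 | 97 |
| south-west | 0.833 | 4 | 1 | 1 | 93 |
| south-west | 1.50 | 9 | 0 | 1 | 89 |
| south-west | 3.00 | 12 | 1 | 9 | 81 |
| south-west | 6.00 | 13 | 1 | 29 | 57 |
| north-east | 0.417 | 5 | 3 | 4 | 94 |
| north-east | 0.833 | 11 | 3 | 1 | 84 |
| north-east | 1.50 | 16 | 1 | 4 | 74 |
| north-east | 3.00 | 23 | 1 | 22 | 52 |
| north-east | 6.00 | 17 | 3 | 54 | 28 |

(readings scatter by 1.5 percentage points)

- the numbers in the tables scatter with a standard deviation of 1.5 percentage points
- steps under discussion: catalyst intermediate B -> free catalyst + target; catalyst intermediate A -> catalyst intermediate B; substrate + free catalyst <-> catalyst intermediate A; target -> over-reaction product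

- which of these there is most of at the end, counted by the substrate in it, dawn (substrate / over-reaction product / target / catalyst intermediate B)
- which of these there is most of at the end, counted by the substrate in it, autumn (substrate / over-reaction product / target / catalyst intermediate B)
- which of these there is most of at the end, counted by the substrate in it, winter (substrate / over-reaction product / target / catalyst intermediate B)
- the largest of these amounts at the end, in percent of the substrate charged, dawn
- the largest of these amounts at the end, in percent of the substrate charged, autumn
- the largest of these amounts at the end, in percent of the substrate charged, winter

Did the count follow the catalyst? The counts, read from scattered readings, stood at a ratio of 2.27 and the catalyst charges at 2.35, so I took the decay as pseudo-first-order, with the count proportional to the charged [free catalyst] times time at this [substrate].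

What count did each new flask get? Scaling from the north-east run gave 0.544 for dawn, 1.09 for autumn and 2.18 for winter. By my reckoning that put substrate at 68.6%, 47.0% and 22.1%.

Who then led? In dawn, my reckoned substrate was more than the rest of the charge together. For autumn I took target from the south-west run's last reading, 13%, which left over-reaction product at 40.0%, so in my reckoning substrate stayed ahead. For winter I took target from the north-east run's last reading, 17%, which gave over-reaction product 60.9%, in my reckoning well ahead of substrate.

The forecast, made from the same runs, named substrate at 68% for dawn, substrate at 46% for autumn and over-reaction product at 64% for winter; its figures differ a little from mine. On autumn it said: “This is a close call, and substrate narrowly leads.”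

The flasks gave substrate at 70.9% in dawn, substrate at 48.4% in autumn and over-reaction product at 65.7% in winter.

    catalyst intermediate B → free catalyst + target (k = 0.140 s⁻¹)
    catalyst intermediate A → catalyst intermediate B (k = 0.670 s⁻¹)
    substrate + free catalyst ⇌ catalyst intermediate A (K = 0.150 M⁻¹, k = 0.940 M⁻¹ s⁻¹)
    target → over-reaction product (k = 0.00860 s⁻¹)

The forecast stood on each question. Winter's recipe differs from dawn's in its free catalyst, and that difference in concentration may be called the main reason for how far winter's substrate fell: without it, winter's substrate stands at 70.9% instead of 20.3%, a shift of 51 percentage points. The count carries to a neighbour flask, winter's recipe with 0.019 M of free catalyst. There I reckoned the count at 0.862, which gives 55.0% substrate. That neighbour flask held 57.0% substrate, with 33.2% over-reaction product.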